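**Plan**
- Cuts: first the ester bond between the ring A carbonyl and the C4 oxygen of ring B. Then ring B itself at C1–C2 and C5–C6. Last, the acyl–oxygen bond that holds the remaining four-carbon acid on the C4 oxygen of ring C.
- Enabling feature: in ring B the methyl-bearing C6 sits next to C1, which carries the ester carbonyl, so C6 and C1 with their substituents are the β- and α-carbons of a but-2-ynoate. C2–C3–C4–C5, with oxygen on C2 and meta to it on C4, is a buta-1,3-diene oxygenated twice at one terminus and once at its C3.
- Forward: ring C comes from orsellinic acid and is acylated on its 4-OH with but-2-ynoic acid. Ring B is grown on that ester by [4+2] cycloaddition and loss of methanol, so the crowded B–C ester is never made from a di-ortho-substituted acid.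
- Ring A is an existing benzene ring (2-methoxy-6-methylphenol) that is oxygenated, methylated and carboxylated. It is joined last to the free 4-OH of ring B, and hydrogenolysis of a single benzyl ester ends the route.
- Stereochemistry: the target has no stereocentre and no configured double bond. The one stereocentre of the cycloadduct is transient.

Key step: step 5

Remark: the enol ether double bonds of the silyl enol ether, the dienolate and the diene derived from methyl acetoacetate are drawn without geometry. Mixtures are expected, and these carbons all end up in aromatic ring B.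

**Step 1**
Reactants: 1 orsellinic acid (2,4-dihydroxy-6-methylbenzoic acid)
Product: 2 benzyl 2,4-dihydroxy-6-methylbenzoate (benzyl orsellinate)
Conditions: BnBr (1.05 equiv), KHCO3 (1.2 equiv), DMF, rt
Reagents that add atoms: benzyl bromide BrCc1ccccc1
Why: Carboxylate O-alkylation (SN2) with a bicarbonate base, which deprotonates only the carboxylic acid and leaves both phenols untouched, while room temperature avoids the easy decarboxylation of 1.

**Step 2**
Reactants: 2 benzyl orsellinate; 3 but-2-ynoic acid
Product: 4 benzyl 4-(but-2-ynoyloxy)-2-hydroxy-6-methylbenzoate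
Conditions: DCC (1.1 equiv), DMAP (5 mol %), CH2Cl2, −10 to 0 °C
Reagents that add atoms: none
Why: Steglich esterification, in which only the 4-OH reacts because the 2-OH is hydrogen-bonded to and shielded by the neighbouring ester carbonyl, and in which low temperature and little DMAP hold back isomerisation of the butynoate to the allenoate.

**Step 3**
Reactants: 5 methyl acetoacetate
Product: 6 methyl 3-(trimethylsilyloxy)but-2-enoate (E/Z mixture)
Conditions: TMSCl, Et3N, hexane, rt; filtration, distillation
Reagents that add atoms: chlorotrimethylsilane C[Si](C)(C)Cl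
Why: O-silylation of the enol form of a β-keto ester with a chlorosilane and a tertiary amine, a standard silyl enol ether formation whose E/Z outcome does not matter here.

**Step 4**
Reactants: 6 methyl 3-(trimethylsilyloxy)but-2-enoate
Product: 8 1-methoxy-1,3-bis(trimethylsilyloxy)buta-1,3-diene, via lithium dienolate 7 (not isolated)
Conditions: LiN(i-Pr)2 (commercial solution, 1.1 equiv), THF, −78 °C; then TMSCl, −78 °C to rt; hexane, filtration, no aqueous work-up
Reagents that add atoms: chlorotrimethylsilane C[Si](C)(C)Cl
Why: Kinetic γ-deprotonation of the vinylogous ester by the lithium amide gives the extended dienolate 7, which the hard chlorosilane traps on oxygen (silyl ketene acetal formation), and the non-aqueous work-up preserves the hydrolytically labile diene.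

**Step 5**
Reactants: 4 benzyl 4-(but-2-ynoyloxy)-2-hydroxy-6-methylbenzoate; 8 1-methoxy-1,3-bis(trimethylsilyloxy)buta-1,3-diene
Product: 12 benzyl 4-[(2,4-dihydroxy-6-methylbenzoyl)oxy]-2-hydroxy-6-methylbenzoate (benzyl lecanorate), via trimethylsilyl ether 9 (not isolated), via cyclohexa-1,4-diene cycloadduct 10 (not isolated), via tris(trimethylsilyl) ether 11 (not isolated)
Conditions: N,O-bis(trimethylsilyl)acetamide (BSA, 1.5 equiv), toluene, 60 °C, 1 h; then 8 (3 equiv, in portions), 120 °C, sealed tube, 48 h; then 1 M HCl, THF, 0 °C to rt
Reagents that add atoms: none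
Why: This is a normal-electron-demand Diels–Alder reaction between the electron-rich diene 8 and the ynoate, whose LUMO the aryloxy group lowers below that of an alkyl ester, run after BSA has capped the only acidic proton (ring C 2-OH) as 9 so that the ketene acetal is not protonated. Ring B closes in intermolecular [4+2] mode from the four diene carbons and the two alkyne carbons, C5–C6 arising from the CH2 terminus and the methyl-bearing β-carbon and C1–C2 from the dioxygenated terminus and the α-carbon. That orientation is the regioselectivity the step needs, and it is secured by the largest HOMO coefficient lying on the CH2 terminus, to which all three oxygens donate, and the largest LUMO coefficient lying on the β-carbon of the ynoate. Cycloadduct 10 aromatises by 1,4-elimination across the ring, and methanol rather than silanol should leave because the methyl ether oxygen is the more basic one and because any Si–O cleavage gives a hemiketal that collapses to the dienone tautomer of the phenol, so that oxygen stays on C2. The ketal carbon of 10 is the only new stereocentre, forms as a racemate without consequence and disappears on aromatisation, just as the double bond geometry of 8 is lost. The closest known reaction type is the benzannulation of alk-2-ynoates with 1-alkoxy-1,3-bis(silyloxy)buta-1,3-dienes to 2,4-dihydroxybenzoates, in which β-alkyl ynoates react slowly, hence the heating, the excess of 8 and the surplus BSA that traps the methanol released.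

**Step 6**
Reactants: 13 2-methoxy-6-methylphenol
Product: 14 2-methoxy-6-methylcyclohexa-2,5-diene-1,4-dione (2-methoxy-6-methyl-1,4-benzoquinone)
Conditions: O2 (1 atm), Co(salen) (5 mol %), DMF, rt
Reagents that add atoms: dioxygen O=O
Why: Aerobic phenol-to-para-quinone oxidation catalysed by the salen complex of divalent cobalt, in which both ortho positions are blocked so that the phenoxyl radical takes up oxygen at the free para carbon.

**Step 7**
Reactants: 14 2-methoxy-6-methyl-1,4-benzoquinone
Product: 16 1,2,5-trimethoxy-3-methylbenzene, via hydroquinone 15 (not isolated)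
Conditions: Na2S2O4, Bu4NBr (cat.), THF/H2O, rt, under N2; then aq KOH, Me2SO4, rt
Reagents that add atoms: dimethyl sulfate COS(=O)(=O)OC
Why: Reductive methylation of a quinone, in which dithionite reduces 14 to the air-sensitive hydroquinone 15 and Williamson-type O-alkylation under phase-transfer conditions methylates both hydroxyls in the same flask before reoxidation can occur.

**Step 8**
Reactants: 16 1,2,5-trimethoxy-3-methylbenzene
Product: 18 3,4,6-trimethoxy-2-methylbenzaldehyde, via iminium chloride 17 (not isolated)
Conditions: POCl3, DMF, 0 to 70 °C; then ice-water, stir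
Reagents that add atoms: N,N-dimethylformamide CN(C)C=O; water O
Why: Vilsmeier–Haack formylation, directed to the ring carbon that is para to one methoxy group and ortho to another, whereas the only other free position lies between two methoxy groups and has no para oxygen, the same preference as in 1,2,4-trimethoxybenzene and orcinol dimethyl ether.

**Step 9**
Reactants: 18 3,4,6-trimethoxy-2-methylbenzaldehyde
Product: 19 3,4,6-trimethoxy-2-methylbenzoic acid
Conditions: NaClO2, NaH2PO4, 2-methyl-2-butene (excess), t-BuOH/H2O, rt
Reagents that add atoms: sodium chlorite [Na+].[O-]Cl=O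
Why: Pinnick oxidation, which turns the hindered electron-rich aldehyde into the acid under buffered conditions while the excess alkene removes hypochlorous acid before it can chlorinate the ring.

**Step 10**
Reactants: 19 3,4,6-trimethoxy-2-methylbenzoic acid; 12 benzyl lecanorate
Product: 21 benzyl 2-hydroxy-4-({2-hydroxy-6-methyl-4-[(3,4,6-trimethoxy-2-methylbenzoyl)oxy]benzoyl}oxy)-6-methylbenzoate, via mixed trifluoroacetic anhydride 20 (not isolated)
Conditions: (CF3CO)2O (2–3 equiv), toluene, rt
Reagents that add atoms: none
Why: Depside coupling through a mixed carboxylic–trifluoroacetic anhydride, whose electron-rich aroyl part is transferred with acylium-like reactivity despite its two ortho substituents, and only to the ring B 4-OH because the 2-OH groups of rings B and C are each chelated to an ortho ester carbonyl.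

**Step 11**
Reactants: 21 benzyl ester of the tridepside
Product: 22 2-hydroxy-4-({2-hydroxy-6-methyl-4-[(3,4,6-trimethoxy-2-methylbenzoyl)oxy]benzoyl}oxy)-6-methylbenzoic acid (CNP0328932.0)
Conditions: H2 (1 atm), 10 % Pd/C, EtOAc, rt
Reagents that add atoms: none
Why: Catalytic hydrogenolysis of the benzyl ester under neutral conditions, which leaves both aryl ester links, the methyl ethers and the decarboxylation-prone salicylic acid unit intact.

**Compound list**
1 | orsellinic acid (2,4-dihydroxy-6-methylbenzoic acid) | Cc1cc(O)cc(O)c1C(=O)O | starting material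
2 | benzyl 2,4-dihydroxy-6-methylbenzoate | Cc1cc(O)cc(O)c1C(=O)OCc1ccccc1 | intermediate
3 | but-2-ynoic acid | CC#CC(=O)O | starting material
4 | benzyl 4-(but-2-ynoyloxy)-2-hydroxy-6-methylbenzoate | CC#CC(=O)Oc1cc(C)c(C(=O)OCc2ccccc2)c(O)c1 | intermediate
5 | methyl acetoacetate | COC(=O)CC(C)=O | starting material
6 | methyl 3-(trimethylsilyloxy)but-2-enoate (E/Z mixture) | COC(=O)C=C(C)O[Si](C)(C)C | intermediate
7 | lithium 1-methoxy-3-(trimethylsilyloxy)buta-1,3-dien-1-olate | [Li+].COC([O-])=CC(=C)O[Si](C)(C)C | intermediate
8 | 1-methoxy-1,3-bis(trimethylsilyloxy)buta-1,3-diene | COC(O[Si](C)(C)C)=CC(=C)O[Si](C)(C)C | intermediate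
9 | benzyl 4-(but-2-ynoyloxy)-6-methyl-2-(trimethylsilyloxy)benzoate | CC#CC(=O)Oc1cc(C)c(C(=O)OCc2ccccc2)c(O[Si](C)(C)C)c1 | intermediate
10 | 4-[(benzyloxy)carbonyl]-3-methyl-5-(trimethylsilyloxy)phenyl 6-methoxy-2-methyl-4,6-bis(trimethylsilyloxy)cyclohexa-1,4-diene-1-carboxylate (racemic) | CC1=C(C(=O)Oc2cc(C)c(C(=O)OCc3ccccc3)c(O[Si](C)(C)C)c2)C(OC)(O[Si](C)(C)C)C=C(O[Si](C)(C)C)C1 | intermediate
11 | benzyl 6-methyl-4-{[6-methyl-2,4-bis(trimethylsilyloxy)benzoyl]oxy}-2-(trimethylsilyloxy)benzoate | Cc1cc(O[Si](C)(C)C)cc(O[Si](C)(C)C)c1C(=O)Oc1cc(C)c(C(=O)OCc2ccccc2)c(O[Si](C)(C)C)c1 | intermediate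
12 | benzyl 4-[(2,4-dihydroxy-6-methylbenzoyl)oxy]-2-hydroxy-6-methylbenzoate (benzyl lecanorate) | Cc1cc(O)cc(O)c1C(=O)Oc1cc(C)c(C(=O)OCc2ccccc2)c(O)c1 | intermediate
13 | 2-methoxy-6-methylphenol | COc1cccc(C)c1O | starting material
14 | 2-methoxy-6-methylcyclohexa-2,5-diene-1,4-dione | COC1=CC(=O)C=C(C)C1=O | intermediate
15 | 2-methoxy-6-methylbenzene-1,4-diol | COc1cc(O)cc(C)c1O | intermediate
16 | 1,2,5-trimethoxy-3-methylbenzene | COc1cc(C)c(OC)c(OC)c1 | intermediate
17 | N-methyl-N-[(3,4,6-trimethoxy-2-methylphenyl)methylidene]methanaminium chloride | COc1cc(OC)c(C=[N+](C)C)c(C)c1OC.[Cl-] | intermediate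
18 | 3,4,6-trimethoxy-2-methylbenzaldehyde | COc1cc(OC)c(C=O)c(C)c1OC | intermediate
19 | 3,4,6-trimethoxy-2-methylbenzoic acid | COc1cc(OC)c(C(=O)O)c(C)c1OC | intermediate
20 | 3,4,6-trimethoxy-2-methylbenzoic trifluoroacetic anhydride | COc1cc(OC)c(C(=O)OC(=O)C(F)(F)F)c(C)c1OC | intermediate
21 | benzyl 2-hydroxy-4-({2-hydroxy-6-methyl-4-[(3,4,6-trimethoxy-2-methylbenzoyl)oxy]benzoyl}oxy)-6-methylbenzoate | COc1cc(OC)c(C(=O)Oc2cc(C)c(C(=O)Oc3cc(C)c(C(=O)OCc4ccccc4)c(O)c3)c(O)c2)c(C)c1OC | intermediate
22 | 2-hydroxy-4-({2-hydroxy-6-methyl-4-[(3,4,6-trimethoxy-2-methylbenzoyl)oxy]benzoyl}oxy)-6-methylbenzoic acid (CNP0328932.0) | COc1cc(OC)c(C(=O)Oc2cc(C)c(C(=O)Oc3cc(C)c(C(=O)O)c(O)c3)c(O)c2)c(C)c1OC | target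

**Step count**
Total step count: 11.
Longest linear sequence: 6 steps (13 to 22 through steps 6, 7, 8, 9, 10 and 11).

**Steps most likely to fail**

**Step 5.**
- Risk: thermal decay and protonolysis of the ketene acetal diene may outrun the slow cycloaddition to the β-methyl ynoate. Simple conjugate addition may also be followed by expulsion of the aryloxide.
- Fallback: it sets out from 4 and returns at 12, and it keeps the same two ring bonds.
- 4 is silylated with BSA to 9 as before. It is then heated neat at 140–160 °C with 5,5-dimethyl-1,3-bis(trimethylsilyloxy)cyclohexa-1,3-diene F1, made in one operation from commercial dimedone with Me3SiOTf and Et3N.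
- This diene is locked s-cis and contains no ketene acetal, so it should tolerate the temperature that the dienophile needs. Its CH terminus is the nucleophilic end and should bond to the β-carbon.
- The racemic bicyclo[2.2.2]octa-2,5-diene adduct F2 aromatises by retro-Diels–Alder extrusion of 2-methylpropene instead of by elimination. No choice of leaving group arises, and the product is 11. The HCl/THF work-up then gives 12.

**Step 10.**
- Risk: acyl transfer from the doubly ortho-substituted acid may be slow. The phenol may be trifluoroacetylated in competition, and the acid may scramble the existing depside link.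
- Fallback: it sets out from 19 and returns at 21. It replaces acid-promoted anhydride transfer by base-mediated acylation with a preformed acyl halide.
- 19 is converted with (COCl)2 and catalytic DMF in CH2Cl2 into 3,4,6-trimethoxy-2-methylbenzoyl chloride F3, which is freed from volatiles.
- F3 is added at 0 °C to 12 and pyridine in CH2Cl2. Only the non-chelated ring B 4-OH is available as a nucleophile there.

**Step 8.**
- Risk: regioselectivity may be poor through attack between the two methoxy groups. Substitution may also be sluggish at the carbon flanked by methyl and methoxy.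
- Fallback: it sets out from 16 and returns at 19, which also bypasses the oxidation of step 9.
- Bromination with NBS in MeCN at 0 °C is strongly para-directing with respect to methoxy and should give 2-bromo-1,4,5-trimethoxy-3-methylbenzene F4.
- Bromine–lithium exchange with n-BuLi in THF at −78 °C gives (3,4,6-trimethoxy-2-methylphenyl)lithium F5.
- Quenching with CO2 gives lithium 3,4,6-trimethoxy-2-methylbenzoate F6, and acidification with aqueous HCl gives 19.

**Further compounds**
F1 | step 5 | 5,5-dimethyl-1,3-bis(trimethylsilyloxy)cyclohexa-1,3-diene | CC1(C)CC(O[Si](C)(C)C)=CC(O[Si](C)(C)C)=C1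
F2 | step 5 | 4-[(benzyloxy)carbonyl]-3-methyl-5-(trimethylsilyloxy)phenyl 3,8,8-trimethyl-1,5-bis(trimethylsilyloxy)bicyclo[2.2.2]octa-2,5-diene-2-carboxylate (racemic) | CC1=C(C(=O)Oc2cc(C)c(C(=O)OCc3ccccc3)c(O[Si](C)(C)C)c2)C2(O[Si](C)(C)C)CC(C)(C)C1C(O[Si](C)(C)C)=C2
F3 | step 10 | 3,4,6-trimethoxy-2-methylbenzoyl chloride | COc1cc(OC)c(C(=O)Cl)c(C)c1OC
F4 | step 8 | 2-bromo-1,4,5-trimethoxy-3-methylbenzene | COc1cc(OC)c(Br)c(C)c1OC
F5 | step 8 | (3,4,6-trimethoxy-2-methylphenyl)lithium | [Li]c1c(C)c(OC)c(OC)cc1OC
F6 | step 8 | lithium 3,4,6-trimethoxy-2-methylbenzoate | [Li+].COc1cc(OC)c(C(=O)[O-])c(C)c1OC
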